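Readings and results come from a simulation on assumed constants.

- The amounts of J and G are the same in theta, epsilon, dusk and midnight, while Q ranges from 10.0 mM to 57 mM.

the same everywhere: J 10 mM
- theta: G 7 mM; Q 15 mM; run made earlier
- epsilon: G 7 mM; Q 57 mM; run made earlier
- dusk: G 7.00 mM; Q 10.0 mM; time 1.0 h
- midnight: G 7.00 mM; Q 40.0 mM; time 0.60 h

- theta (time / min: X / %): 5.00: 3.2; 8.00: 4.8; 12.0: 9.7; 15.0: 10.4; 25.0: 16.6; 40.0: 18.1; 60.0: 21.1
- epsilon (time / min: X / %): 8.00: 15.4; 15.0: 22.3; 25.0: 24.9; 30.0: 26.6; 40.0: 26.9; 50.0: 29.0; 60.0: 30.5

(scatter of a reading: 1 percentage point)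

* which one finishes higher in amount of X, in percent of the J charged ("neither" within 2 percentage points) (dusk / midnight / neither)
* amount of X at the end, in percent of the J charged, dusk
* amount of X at the end, in percent of the J charged, midnight

- the earlier runs were read with a standard deviation of 1 percentage point
- a reading or a percentage of X counts all its forms, free or not

- I fold the charges into one number, the Q share: Q charged as a fraction of J and G charged together. It is 0.882 in theta, 0.588 in dusk, 2.35 in midnight and 3.35 in epsilon.
- Below a share of one, I suppose Q is the limiting reagent, so X should follow the share. Theta's last reading, at 60.0 min, gives a yield per share, X per unit of Q share, of 23.9%, a reading with its scatter.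
- For dusk, which stops at the same time, that gives 14.1%.
- One number is not enough for epsilon, whose share is above one: it gives 80.1% there, more than the 30.5% read. So for midnight, stopped at 0.60 h, I take epsilon's 26.9% at 40.0 min.
- The forecast says midnight, with 16.5% (13.5% to 19.5%) for dusk and 24.5% (21.5% to 27.5%) for midnight, holding that “the reaction is roughly first order in Q”. My dusk figure is lower than its figure and my midnight figure higher.
- The flasks give 13.3% for dusk and 26.5% for midnight, so midnight finishes higher.

    J + X ⇌ L, settled at all times (K = 56.0 /M)
    J + Q → D (k = 26.0 /M/min)
    Q + G → Z (k = 9.70 /M/min)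
    D + Z → X (k = 11.0 /M/min)
    2 D → E (k = 18.0 /M/min)

- Q is what separates them: midnight with dusk's charge of Q ends at 11.4% instead of 26.5%. In the scheme J and G each take up Q, as the share counts them, and dusk keeps 0.0504% of its Q at the end while midnight keeps 57.5%. A neighbouring flask, the same as dusk but with 17 mM of Q, has a share of 1.00, so the yield per share gives 23.9%, and that flask ends at 24.4%.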